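You asked for a quick number on the small charge, so here is how I took it.

| flask | free monomer | initiator | remark | time |
|---|---|---|---|---|
| oak | 0.11 M | 1.9 mol% | run made earlier |  |
| flask | 0.11 M | 0.95 mol% |  | 6.0 min |

oak run (percent of the free monomer charged)

| time / s | monomer in chains / % | free monomer / % |
|---|---|---|
| 20.0 | 1.4 | 99.1 |
| 40.0 | 3.1 | 93.6 |
| 60.0 | 6.3 | 91.0 |
| 80.0 | 10.4 | 87.9 |
| 120 | 14.8 | 80.0 |

(each reading ± 1 percentage point)

* whether the average number of monomer units in a chain (chains begun, living or dead) reaches 20 by 6.0 min (yes / no)
* average number of monomer units in a chain (chains begun, living or dead) at 6.0 min

- the average divides the monomer in chains by the number of chains begun, living and dead together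
- the earlier runs do not show the number of chains; that part of a forecast is a guess
- no earlier run changes the charge of initiator; that part of a forecast is a guess

I reckoned with one quantity, the needed share: the percentage of the free monomer charged that must stand in chains for the wanted length if every initiator begins one chain. It is the wanted length times the loading, 19.0%, and the average length here is the number-average degree of polymerisation.

The flask carried half the oak loading, and the oak run read 14.8% in chains at 120 s. I guessed that chains fill in proportion to the loading and steadily over time, so I expected 22.2% at 6.0 min. I then computed only the correction to the needed share: 3.2 percentage points above it, while the scatter of that one reading, scaled alike, came to 1.5 points. So I said yes, with a length of 23.4.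

Your forecast also said yes, with 25, a little longer than mine, and it took the same count, “If every initiator starts a chain”. That count and the scaling were guesses in both reckonings.

The flask gave yes, with 23.6 at 6.0 min, and it reached the wanted length at 4.40 min.

    free monomer + initiator → living end + monomer in chains (k = 9.61 M⁻¹ min⁻¹)
    free monomer + living end → monomer in chains + living end, rate k2*[living end]*[free monomer] (k = 201 M⁻¹ min⁻¹)
    monomer in chains + living end → free monomer + living end, rate k3*[living end] as long as [monomer in chains] is above zero (k = 13.3 min⁻¹)
    free monomer → uncatalysed product (k = 0.0235 min⁻¹)
    initiator → spent initiator (k = 0.0922 min⁻¹)

At 6.00 min the flask held 20.4% in chains, above the needed share of 19.0%, beside 11.6% of uncatalysed product. At 60.0 min the monomer in chains of the flask stood far below the same needed share, at 0.00873%, with 72.0% as uncatalysed product.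

(The runs come from a simulation on assumed constants.)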